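- Target, as I read the runs, needs a second partner on a starting material that already holds one. I therefore follow the partner still spare.

| flask | starting material | partner | remark | time |
|---|---|---|---|---|
| dawn | 20 mM | 1.1 equiv | run made earlier |  |
| summer | 63 mM | 1.1 equiv | run made earlier |  |
| noon | 25 mM | 3 equiv | run made earlier |  |
| south-west | 100 mM | 1.10 equiv |  | 2.5 min |
| north | 50 mM | 1.10 equiv |  | 2.5 min |
| south | 25 mM | 4.40 equiv |  | 2.5 min |
| west | 25 mM | 1.10 equiv |  | 2.5 min |
| north-east | 100 mM | 2.20 equiv |  | 2.5 min |
| north-west | 40 mM | 4.40 equiv |  | 2.5 min |

| run | time / s | target / % | starting material / % |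
|---|---|---|---|
| dawn | 12.0 | 2.3 | 30.8 |
| dawn | 40.0 | 1.6 | 32.6 |
| dawn | 60.0 | 1.8 | 34.7 |
| dawn | 120 | 0 | 39.3 |
| summer | 25.0 | 13.8 | 21.5 |
| summer | 50.0 | 17.0 | 22.2 |
| summer | 80.0 | 16.6 | 23.9 |
| summer | 120 | 14.1 | 24.4 |
| noon | 25.0 | 41.5 | 6.5 |
| noon | 50.0 | 44.9 | 9.0 |
| noon | 80.0 | 38.9 | 13.7 |
| noon | 120 | 26.0 | 17.1 |

(each reading ± 0.5 percentage points)

* all flasks from highest to lowest amount of target, in percent of the starting material charged, at 2.5 min (south-west / north / south / west / north-east / north-west)
* the amount of target, in percent of the starting material charged of the flask you put first, at 2.5 min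
* the amount of target, in percent of the starting material charged of the flask you put last, at 2.5 min

- a reading or a percentage of target counts all its forms, free or not

- **Main step only.** Starting material binds one partner fast. Dawn's first reading gives a binding constant of 0.275 /mM.
- In north-east, a first pass leaves 3.03% of the charge unbound. Put back in, that becomes 2.86%.
- The spare partner in north-east is then 1.23 of the charge.
- **One more step.** At noon's peak reading, I count one partner in the bound rest and two in target. That leaves 1.64 spare.
- The pull is target over bound rest, per unit of spare partner, at noon's charge: 0.594. I scale it with the charge, so north-east has 2.37.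
- Target uses up spare partner, so I iterate. The first round gives 72.3% of the charge as target.
- Taking that target off the spare partner gives 53.0%. Once more gives 60.6%, and I commit to that.
- **The rest.** Noon's target falls from 44.9% at 50.0 s to 26.0% at 120 s. I therefore expect north-east at or below my number.
- The forecast gives north-east > north-west > south > south-west > north > west, with 50% first and 1% last, saying “North-east has the largest pool”, and its top is lower than mine.
- The flasks give north-east > north-west > south > south-west > north > west, with 70.8% first and 0.497% last, so north-east stands higher than my reckoning.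

    starting material + partner ⇌ intermediate A (K = 260 /M, k = 21.0 /M/s)
    starting material ⇌ intermediate B (K = 0.470, k = 0.0150 /s)
    intermediate A ⇌ intermediate C (K = 0.360, k = 0.00150 /s)
    partner + intermediate A ⇌ target (K = 5.60 /M, k = 1.30 /M/s)
    partner → decomposed reagent (k = 0.0190 /s)
    2 starting material → self-condensation product (k = 0.0880 /M/s)
    crystals ⇌ target, rate k7*(cs7 - [target]) while solid is left; crystals form when [target] > cs7 (solubility = 0.980 mM, k = 0.960 /s)

- North-east has not come to rest. Its pull, read at 2.50 min, is 45.5, not 2.37, with crystals at 69.9% of its 70.8% target. In north-west, the pull scales to 0.950. Its rounds give 74.3%, then 69.7%, and that flask holds 68.0%. Left until 25.0 min, north-east keeps 0.265% target.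

The runs come from a simulation from invented constants.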